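**Retrosynthetic overview**

- Alcohol 1 is oxidised to aldehyde 2; then 2, heptan-2-one 3 and acetaldehyde 4 are joined in one flask (via aldol 5 and hemiacetal 6) to give target 7, which is their formal 1:1:1 adduct.
- Key disconnections of 7 (chain numbered from the benzylic carbon C1): C3–C4 by an aldol retron (carbinol C3 linked through C4H2 to the oxygenated C5) and, in the same operation, C5–H together with O3–acetyl by a Tishchenko retron.
- Enabling feature: the acyclic O3–C3–C4H2–C5(O) 1,3-dioxygen triad, with the ester on O3 and the free hydroxyl on C5 in an anti relationship. O3 can carry an acetaldehyde hemiacetal and pass its hydride to C5 through a six-membered metal chelate, so the C5 configuration and the site of the acetate both follow from C3.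
- Rings: none is formed at any stage; the dimethoxybenzene ring is bought with 1.

Key step: step 2

Assumption: (S,S)-ProPhenol·Zn2 is taken to direct the zinc enolate to the Re face of an aliphatic aldehyde (3S product); the sense is to be checked by chiral HPLC on a sample of 5 in the first run, and the (R,R)-ligand is used with no other change if it is the opposite.

**Route**

Step 1
Reactants: 1 3-(3,4-dimethoxyphenyl)propan-1-ol
Product: 2 3-(3,4-dimethoxyphenyl)propanal
Conditions: TEMPO (10 mol%), PhI(OAc)2 (1.1 equiv), CH2Cl2, rt
Reagents that add atoms: none
Why: The TEMPO/PhI(OAc)2 oxoammonium oxidation of a primary alcohol should stop at the aldehyde and leave the electron-rich dimethoxybenzene ring untouched; no stereocentre is involved.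

Step 2
Reactants: 2 3-(3,4-dimethoxyphenyl)propanal; 3 heptan-2-one; 4 acetaldehyde
Product: 7 (3S,5S)-1-(3,4-dimethoxyphenyl)-5-hydroxydecan-3-yl acetate, via (S)-aldol 5 (not isolated), via hemiacetal 6 (not isolated)
Conditions: (S,S)-ProPhenol (10 mol%), Et2Zn (20 mol%), 4 Å MS, THF, 3 (5 equiv), 5 °C; then 4 (10 equiv), SmI2 (30 mol%), THF, −10 °C
Reagents that add atoms: none
Why: Proposed new method: a catalyst-controlled direct aldol addition is relayed in the same flask into a samarium-catalysed intramolecular Tishchenko reduction fed by a second aldehyde, the closest known reaction types being the dinuclear zinc–ProPhenol direct aldol addition of methyl ketones to aldehydes, the Evans–Tishchenko reduction of β-hydroxy ketones with acetaldehyde and the racemic one-flask samarium-catalysed aldol–Tishchenko reaction of methyl ketones, and the reasoning being that the first stage ends in a neutral, kinetically stable aliphatic aldol whose free hydroxyl is all that the second stage requires. Mechanism: the Zn2 catalyst deprotonates 3 at its methyl group, the zinc enolate adds to zinc-bound 2 to forge C4–C3, proton transfer from further 3 releases 5, and Sm(III) (formed when SmI2 meets 4) then bridges O3 and the C5 carbonyl so that O3 adds to 4 to give hemiacetal 6, whose C–H is delivered to C5 through a chair-like six-membered transition state while its carbon becomes the acetyl carbon. No ring is closed, the six-membered samarium chelate existing only in the transition state. C3 is set by the chiral zinc catalyst (Re-face attack on 2 gives 3S) and C5 by 1,3-induction from C3 inside the chelate (internal hydride delivery gives 5S). The step needs site-selective enolisation of 3 (methyl against methylene, secured by the lower steric demand of the CH3 terminus in the bimetallic pocket and by the excess of 3), discrimination between the two aldehydes (secured by adding 4 only after 2 is consumed and by the slow retro-aldol cleavage of an aliphatic aldol at −10 °C) and acylation of O3 alone (secured by the mechanism, since only the oxygen that carried the hemiacetal can end as the ester oxygen).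

**Compound list**

1 | 3-(3,4-dimethoxyphenyl)propan-1-ol | OCCCc1ccc(OC)c(OC)c1 | starting material
2 | 3-(3,4-dimethoxyphenyl)propanal | O=CCCc1ccc(OC)c(OC)c1 | intermediate
3 | heptan-2-one | CCCCCC(C)=O | starting material
4 | acetaldehyde | CC=O | starting material
5 | (S)-1-(3,4-dimethoxyphenyl)-3-hydroxydecan-5-one | CCCCCC(=O)C[C@H](CCc1ccc(OC)c(OC)c1)O | intermediate
6 | (3S)-1-(3,4-dimethoxyphenyl)-3-(1-hydroxyethoxy)decan-5-one (samarium-bound in the flask; hemiacetal carbon not defined) | CCCCCC(=O)C[C@H](CCc1ccc(OC)c(OC)c1)OC(C)O | intermediate
7 | (3S,5S)-1-(3,4-dimethoxyphenyl)-5-hydroxydecan-3-yl acetate | CCCCC[C@H](O)C[C@H](CCc1ccc(OC)c(OC)c1)OC(C)=O | target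

**Step count and risks**

Total step count: 2. Longest linear sequence: 2.

The route has two steps, so the key step is entered once for each of its two stages.

1. Step 2, aldol stage (bears the label "Proposed new method:"). Process: the zinc alkoxide may enolise the α-unbranched aldehyde 2 (self-condensation) or enolise 3 at C3 as well as at C1, and facial control in the addition may be incomplete; any loss of regio- or enantiopurity would pass unchanged through the Tishchenko stage. Fallback with known chemistry, setting out from 3 and coming back to the route at 5: 3 is deprotonated on the methyl side with LDA and silylated with Me3SiCl (THF, −78 °C) to the kinetic enol silane 2-(trimethylsilyloxy)hept-1-ene F1. A Mukaiyama aldol addition of F1 to 2, catalysed by the B-butyl oxazaborolidine of N-tosyltryptophan (the enantiomer that directs Re-face attack; 20 mol%, EtCN, −78 °C; then 1 M HCl), should give 5 as an isolated compound, since Lewis-acid conditions do not enolise the aldehyde and the nucleophile is regiodefined. Compound 5 is then taken to 7 with 4 and SmI2 in a separate, standard Evans–Tishchenko operation.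

2. Step 2, Tishchenko stage (same labelled step). Process: the samarium catalyst may be sequestered by the zinc–ProPhenol residues or drained by a parasitic aldol–Tishchenko reaction between the excess of 3 and 4; hydride transfer would then slow and the acetyl group could migrate from O3 to O5 on the Lewis-acidic alkoxide. Fallback with known chemistry, setting out from 5 (isolated by chromatography after the aldol stage) and coming back at 7: 5 is acetylated on O3 (Ac2O, pyridine, 0 °C) to (S)-1-(3,4-dimethoxyphenyl)-5-oxodecan-3-yl acetate F2. The C5 ketone of F2 is then reduced under catalyst control by a ketoreductase (NADPH-dependent alcohol dehydrogenase selected from a commercial panel for the 5S alcohol; NADP+, i-PrOH, phosphate buffer pH 7, DMSO, 30 °C), which should give 7 with the acetate fixed on O3 before the C5 hydroxyl exists.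

3. Step 1. Process: over-oxidation to the carboxylic acid and aldol self-condensation of 2 during concentration or storage; traces of acid would quench the zinc alkoxide catalyst of step 2. Fallback, setting out from 1 and coming back at 2: the crude oxidation mixture is not concentrated but shaken with saturated aqueous NaHSO3 to precipitate the bisulfite adduct sodium 3-(3,4-dimethoxyphenyl)-1-hydroxypropane-1-sulfonate F3. This solid is filtered, washed free of acid and iodobenzene, stored, and cleaved with aqueous Na2CO3/EtOAc directly before step 2 to release pure 2.

Further compounds
F1 | step 2 | 2-(trimethylsilyloxy)hept-1-ene | C=C(CCCCC)O[Si](C)(C)C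
F2 | step 2 | (S)-1-(3,4-dimethoxyphenyl)-5-oxodecan-3-yl acetate | CCCCCC(=O)C[C@H](CCc1ccc(OC)c(OC)c1)OC(C)=O
F3 | step 1 | sodium 3-(3,4-dimethoxyphenyl)-1-hydroxypropane-1-sulfonate | [Na+].[O-]S(=O)(=O)C(O)CCc1ccc(OC)c(OC)c1
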